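Charge nothing yet: first reckon what the order of addition is worth, as a small correction to the plain flask, then choose the recipe for homo product.

| setting | ochre | green | blue | alder | maple | oak | cedar | elm |
|---|---|---|---|---|---|---|---|---|
| substrate | 0.50 M | 0.50 M | 0.50 M | 0.50 M | 0.50 M (in portions, 5, over 6.0 min) | 0.50 M | 0.50 M (fed, over 6.0 min) | 0.50 M |
| partner | 1 equiv | 0.67 equiv | 1.5 equiv | 1.00 equiv (fed, over 6.0 min) | 1.00 equiv | 1.00 equiv | 1.00 equiv | 1.00 equiv (fed, over 40 s) |
| remark | run made earlier | run made earlier | run made earlier | all else is in the flask from the start; the feed brings no volume worth counting | first portion at the start, last at 6.0 min | everything together at the start | all else is in the flask from the start; the feed brings no volume worth counting | all else is in the flask from the start; the feed brings no volume worth counting |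
| time |  |  |  | 30 min | 30 min | 30 min | 30 min | 30 min |

| run | time / min | homo product / % | target / % |
|---|---|---|---|
| ochre | 1.33 | 1 | 4 |
| ochre | 2.50 | 9 | 0 |
| ochre | 5.00 | 28 | 9 |
| ochre | 10.0 | 41 | 6 |
| ochre | 20.0 | 49 | 3 |
| green | 6.00 | 30 | 3 |
| green | 12.0 | 44 | 3 |
| green | 20.0 | 54 | 3 |
| green | 25.0 | 57 | 0 |
| green | 30.0 | 57 | 4 |
| blue | 2.50 | 11 | 1 |
| blue | 5.00 | 22 | 9 |
| blue | 8.00 | 32 | 8 |
| blue | 15.0 | 38 | 6 |
| blue | 30.0 | 41 | 2 |

(each reading ± 2 percentage points)

* the flask that comes out highest in amount of homo product, in percent of the substrate charged, or "all alike" when all lie within 1.5 percentage points (alder / maple / oak / cedar / elm / all alike)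
* homo product at the end, in percent of the substrate charged, alder
* homo product at the end, in percent of the substrate charged, maple
* homo product at the end, in percent of the substrate charged, oak
* homo product at the end, in percent of the substrate charged, cedar
* homo product at the end, in percent of the substrate charged, elm

- percent here means substrate units held: one homo product counts as two
- the numbers in the tables scatter with a standard deviation of 2 percentage points

1. Base. Green and blue stand at 57% and 41% at 30 min, a fall of 16 points over 0.830 equiv of partner. A straight line between them gives B = 50.6% at 1.00 equiv, which is our figure for oak.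

2. Lag. Let L be the mean time by which partner arrives after substrate (the first moment of the dosing curve). A steady feed over 6.0 min gives 3.00 min, with partner behind in alder and substrate behind in cedar. Maple's portions, 1.50 min apart, have the same mean as cedar's feed, so we reckon maple with cedar. Elm's L is 20.0 s.

3. Window. Ochre holds 41% at 10.0 min and 49% at 20.0 min, so we take W = 10.0 min as the working window, with 83.7% of the later reading already there. Averaged over W, a lag L leaves the flask short by the fraction L/W of its partner.

4. Correction. The fall per equivalent, times that shortage, gives 5.8 points at the slow-feed lag. This is the lag shift: the points of final homo product moved by a mean lag of one reagent behind the other.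

5. Decision. We reckon alder at 56.4%, elm at 51.3%, and cedar and maple at 44.8%. The shift is larger than the scatter of 2 points, so we would charge alder.

The forecast also names alder, with alder 55%, maple 48%, oak 51%, cedar 47% and elm 52%: "Feeding partner slowly leaves substrate alone early, which raises homo". On maple it stands 3.1 points above our figure.

The flasks give alder as highest: alder 55.6%, maple 42.4%, oak 49.2%, cedar 42.8%, elm 49.9%.

    2 open intermediate → homo product (k = 0.00530 M⁻¹ s⁻¹)
    open intermediate + second intermediate → target (k = 0.0110 M⁻¹ s⁻¹)
    target → over-reaction product (k = 0.00680 s⁻¹)
    partner → second intermediate (k = 0.00230 s⁻¹)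
    substrate ⇌ open intermediate (K = 2.20, k = 0.00760 s⁻¹)
    target ⇌ isomer of the product (K = 0.130, k = 0.00750 s⁻¹)
    partner ⇌ dormant form (K = 1.30, k = 0.00760 s⁻¹)

Alder stands 6.4 points above oak and cedar 6.4 points below it, against a lag shift of 5.8 points, and maple lies beside cedar. Now take a neighbouring flask: alder at 0.20 M of substrate, with the equivalents held. If W stretches inversely with concentration, as for a second-order reaction, the lag shift becomes 2.3 points, and with B held we reckon base plus shift at 53.0% for a finished flask. At 30 min this neighbouring flask holds 45.3% of homo product, with 7.08% of substrate and 13.8% of open intermediate unconverted.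

(The data were computed for an exercise; noise was put on by code.)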